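Hansforester A is cut at its four ester bonds into an orsellinate (ring A), two (R)-3-hydroxybutanoate linkers and two arenes. The key step exploits the substitution pattern of ring C (carboxyl on C1, hydroxyls on C2 and C4, the (R)-2-oxypropyl chain on C6) and the fact that ring D is ring C without the C1 carboxyl, so a single annulation product supplies both rings. It is made in one operation by Michael addition of dimethyl malonate to an (R,E)-6-silyloxyhept-3-en-2-one (bond C1–C6) and Claisen ring closure (bond C2–C3). The precursor is this chiral-pool enone with its oxygen masked as a robust triisopropylsilyl ether.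

Key step: step 4

Remarks on the chemistry
- Labels: ring A is the orsellinate ring, ring C the central 2,4-dihydroxybenzoate ring, ring D the terminal resorcinol ring. Linker 1 and linker 2 are the (R)-3-oxybutanoate units between rings A and C and between rings C and D.
- All four stereocentres of the target are (R). Each is taken from an (R)-3-hydroxybutanoate, and every ester bond of the main route is made by acylating the alcohol oxygen, so each centre is carried through with retention.
- The side-chain oxygen is carried as a triisopropylsilyl ether instead of a smaller silyl ether. A free hydroxyl beside the ring C carboxyl would close to a six-membered lactone, so the group must survive hot methoxide, the aromatisation and hot hydroxide.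
- Assumption: sodium (R)-3-hydroxybutanoate is taken as a commercial salt. The linker carboxyl is masked as an allyl ester because a β-acyloxy ester does not tolerate basic hydrolysis.
- Equivalents in the Conditions lines are planned amounts.

Step 1
Reactants: 1 methyl (R)-3-hydroxybutanoate
Product: 2 methyl (R)-3-(triisopropylsilyloxy)butanoate
Conditions: i-Pr3SiOTf, 2,6-lutidine, CH2Cl2, 0 °C to rt
Reagents that add atoms: triisopropylsilyl trifluoromethanesulfonate, CC(C)[Si](OS(=O)(=O)C(F)(F)F)(C(C)C)C(C)C
Why: O-silylation of a secondary alcohol with a silyl triflate and a hindered pyridine base should be fast and does not touch the stereocentre.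

Step 2
Reactants: 2 methyl (R)-3-(triisopropylsilyloxy)butanoate
Product: 3 (R)-3-(triisopropylsilyloxy)butanal
Conditions: i-Bu2AlH (1.05 equiv), CH2Cl2, −78 °C; MeOH, then aqueous potassium sodium tartrate (KNaC4H4O6)
Reagents that add atoms: none
Why: Partial reduction of an ester by diisobutylaluminium hydride at low temperature should stop at the tetrahedral aluminium hemiacetal, which gives the aldehyde only on work-up, and the β-stereocentre cannot epimerise.

Step 3
Reactants: 3 (R)-3-(triisopropylsilyloxy)butanal; 4 1-(triphenylphosphoranylidene)propan-2-one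
Product: 5 (R,E)-6-(triisopropylsilyloxy)hept-3-en-2-one
Conditions: CH2Cl2, reflux
Reagents that add atoms: none
Why: Wittig olefination with a stabilised acyl ylide should give the (E)-enone, and the neutral conditions should not eliminate the β-silyloxy group.

Step 4
Reactants: 5 (R,E)-6-(triisopropylsilyloxy)hept-3-en-2-one; 6 dimethyl malonate
Product: 8 methyl 2,4-dioxo-6-[(R)-2-(triisopropylsilyloxy)propyl]cyclohexane-1-carboxylate, via Michael adduct 7 (not isolated)
Conditions: dimethyl malonate (1.2 equiv), NaOMe (1.1 equiv), MeOH, rt then reflux; cold 1 M HCl to pH 3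
Reagents that add atoms: none
Why: Sodiomalonate adds in a conjugate (Michael) fashion to C4 of the enone and creates ring bond C1–C6; proton exchange then gives the methyl-side ketone enolate, which attacks one malonate ester carbonyl in a Claisen (Dieckmann-type) condensation, creating ring bond C2–C3 with loss of methoxide. The closest known reaction type is the malonate–enone Michael–Claisen annulation that gives 6-alkyl-2,4-dioxocyclohexanecarboxylates, the usual precursors of alkylresorcylates. The ring closes in a 6-exo-trig mode (enolate carbon onto an ester carbonyl whose C=O lies outside the new ring), and the regiochemistry is fixed because the methylene-side enolate could only form a four-membered ring. Two ring stereocentres (C1 and C6) arise without control and are erased on aromatisation, while the side-chain (R) centre takes no part. The step needs 1,4-addition to outrun γ-deprotonation of the enone, which would expel the δ-silyloxy group by vinylogous E1cB elimination; the soft, weakly basic malonate anion, kept in slight excess over NaOMe, and the poor silyloxide leaving group should secure this. Deprotonation of the product to its stabilised dione enolate pulls both equilibria forward.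

Step 5
Reactants: 8 methyl 2,4-dioxo-6-[(R)-2-(triisopropylsilyloxy)propyl]cyclohexane-1-carboxylate
Product: 9 methyl 2,4-dihydroxy-6-[(R)-2-(triisopropylsilyloxy)propyl]benzoate
Conditions: I2 (20 mol %), DMSO, 80 °C
Reagents that add atoms: none
Why: Iodine-catalysed oxidative aromatisation (α-iodination of the enolised dione, loss of HI, tautomerisation, with dimethyl sulfoxide returning HI to I2) is an established dehydrogenation of 2,4-dioxocyclohexanecarboxylates to 2,4-dihydroxybenzoates and keeps the acid concentration catalytic, so the silyl ether should hold.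

Step 6
Reactants: 9 methyl 2,4-dihydroxy-6-[(R)-2-(triisopropylsilyloxy)propyl]benzoate
Product: 10 methyl 2,4-bis(benzyloxy)-6-[(R)-2-(triisopropylsilyloxy)propyl]benzoate
Conditions: BnBr (2.5 equiv), K2CO3, DMF, 60 °C
Reagents that add atoms: benzyl bromide, BrCc1ccccc1
Why: Williamson ether synthesis should O-benzylate both phenols, including the hydrogen-bonded C2 hydroxyl once warmed in DMF, while the methyl ester and the silyl ether are inert to carbonate.

Step 7
Reactants: 10 methyl 2,4-bis(benzyloxy)-6-[(R)-2-(triisopropylsilyloxy)propyl]benzoate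
Product: 11 2,4-bis(benzyloxy)-6-[(R)-2-(triisopropylsilyloxy)propyl]benzoic acid
Conditions: KOH, dioxane/MeOH/H2O, 90 °C; cold 1 M HCl to pH 3
Reagents that add atoms: potassium hydroxide, [K+].[OH-]
Why: Saponification of the doubly ortho-substituted methyl benzoate needs forcing hydroxide but is standard for 2,4-bis(benzyloxy)-6-alkylbenzoates, and the triisopropylsilyl ether, which must stay on so that the acid cannot lactonise on acidification, should withstand it.

Step 8
Reactants: 12 sodium (R)-3-hydroxybutanoate
Product: 13 allyl (R)-3-hydroxybutanoate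
Conditions: allyl bromide, DMF, 40 °C
Reagents that add atoms: allyl bromide, C=CCBr
Why: SN2 O-alkylation of the carboxylate in a dipolar aprotic solvent should give the allyl ester without touching the free secondary alcohol or its stereocentre.

Step 9
Reactants: 11 2,4-bis(benzyloxy)-6-[(R)-2-(triisopropylsilyloxy)propyl]benzoic acid; 13 allyl (R)-3-hydroxybutanoate
Product: 15 allyl (R)-3-({2,4-bis(benzyloxy)-6-[(R)-2-(triisopropylsilyloxy)propyl]benzoyl}oxy)butanoate, via acid chloride 14 (not isolated)
Conditions: 1-chloro-N,N,2-trimethylprop-1-en-1-amine, CH2Cl2, 0 °C to rt; then 13 (1.5 equiv), Et3N, DMAP, CH2Cl2, rt to 40 °C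
Reagents that add atoms: none
Why: The α-chloroenamine turns the hindered acid into its acyl chloride under neutral, HCl-free conditions that spare the silyl ether, and DMAP-catalysed acylation of the secondary alcohol (nucleophilic acyl substitution) then forms the ester with retention, since the alcohol C–O bond is not broken.

Step 10
Reactants: 15 allyl (R)-3-({2,4-bis(benzyloxy)-6-[(R)-2-(triisopropylsilyloxy)propyl]benzoyl}oxy)butanoate
Product: 16 (R)-3-({2,4-bis(benzyloxy)-6-[(R)-2-(triisopropylsilyloxy)propyl]benzoyl}oxy)butanoic acid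
Conditions: Pd(PPh3)4 (5 mol %), morpholine, THF, rt; aqueous citric acid work-up
Reagents that add atoms: none
Why: In this Tsuji–Trost-type deallylation zerovalent palladium ionises the allyl ester to a π-allyl complex that morpholine captures, which frees the acid without a base strong enough to eliminate the β-aroyloxy group.

Step 11
Reactants: 9 methyl 2,4-dihydroxy-6-[(R)-2-(triisopropylsilyloxy)propyl]benzoate
Product: 17 5-[(R)-2-(triisopropylsilyloxy)propyl]benzene-1,3-diol
Conditions: NaOH, MeOH/H2O, reflux, argon; then AcOH to pH 5, 80 °C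
Reagents that add atoms: none
Why: Saponification followed by protodecarboxylation of a 2,4-dihydroxybenzoic acid, whose ipso carbon is activated for protonation by the ortho and para hydroxyls, should give the 5-alkylresorcinol under mildly acidic conditions that the silyl ether survives, so that no free side-chain hydroxyl can lactonise before CO2 is lost.

Step 12
Reactants: 17 5-[(R)-2-(triisopropylsilyloxy)propyl]benzene-1,3-diol
Product: 18 {[(R)-1-[3,5-bis(benzyloxy)phenyl]propan-2-yl]oxy}triisopropylsilane
Conditions: BnBr (2.3 equiv), K2CO3, acetone, reflux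
Reagents that add atoms: benzyl bromide, BrCc1ccccc1
Why: Williamson ether synthesis on both resorcinol hydroxyls with carbonate in acetone, where O-alkylation should prevail over C-alkylation.

Step 13
Reactants: 18 {[(R)-1-[3,5-bis(benzyloxy)phenyl]propan-2-yl]oxy}triisopropylsilane
Product: 19 (R)-1-[3,5-bis(benzyloxy)phenyl]propan-2-ol
Conditions: Bu4NF, THF, rt to 50 °C
Reagents that add atoms: none
Why: Fluoride-mediated desilylation is driven by the strong Si–F bond, and as no ester is present the basicity of the reagent is of no concern and the stereocentre is untouched.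

Step 14
Reactants: 20 orsellinic acid
Product: 21 benzyl 2,4-bis(benzyloxy)-6-methylbenzoate
Conditions: BnBr (3.5 equiv), K2CO3, DMF, 60 °C
Reagents that add atoms: benzyl bromide, BrCc1ccccc1
Why: Exhaustive benzylation (carboxylate alkylation plus Williamson ether synthesis) should protect all three acidic groups in one operation.

Step 15
Reactants: 21 benzyl 2,4-bis(benzyloxy)-6-methylbenzoate
Product: 22 2,4-bis(benzyloxy)-6-methylbenzoic acid
Conditions: KOH, dioxane/MeOH/H2O, 90 °C; 1 M HCl to pH 3
Reagents that add atoms: potassium hydroxide, [K+].[OH-]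
Why: Saponification of the hindered benzyl ester with hot hydroxide should free the acid and leave the two benzyl aryl ethers untouched.

Step 16
Reactants: 22 2,4-bis(benzyloxy)-6-methylbenzoic acid; 13 allyl (R)-3-hydroxybutanoate
Product: 24 allyl (R)-3-{[2,4-bis(benzyloxy)-6-methylbenzoyl]oxy}butanoate, via acid chloride 23 (not isolated)
Conditions: 1-chloro-N,N,2-trimethylprop-1-en-1-amine, CH2Cl2, 0 °C to rt; then 13 (1.5 equiv), Et3N, DMAP, CH2Cl2, rt to 40 °C
Reagents that add atoms: none
Why: Acyl chloride formation with the α-chloroenamine followed by DMAP-catalysed acylation of the secondary alcohol, as in step 9, should form the ring A ester of linker 1 with retention at the (R) centre.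

Step 17
Reactants: 24 allyl (R)-3-{[2,4-bis(benzyloxy)-6-methylbenzoyl]oxy}butanoate
Product: 25 (R)-3-{[2,4-bis(benzyloxy)-6-methylbenzoyl]oxy}butanoic acid
Conditions: Pd(PPh3)4 (5 mol %), morpholine, THF, rt; aqueous citric acid work-up
Reagents that add atoms: none
Why: Tsuji–Trost-type deallylation with zerovalent palladium and morpholine as allyl acceptor should free the linker acid under conditions too mild for β-elimination.

Step 18
Reactants: 16 (R)-3-({2,4-bis(benzyloxy)-6-[(R)-2-(triisopropylsilyloxy)propyl]benzoyl}oxy)butanoic acid; 19 (R)-1-[3,5-bis(benzyloxy)phenyl]propan-2-ol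
Product: 26 (R)-1-[3,5-bis(benzyloxy)phenyl]propan-2-yl (R)-3-({2,4-bis(benzyloxy)-6-[(R)-2-(triisopropylsilyloxy)propyl]benzoyl}oxy)butanoate
Conditions: DCC, DMAP (cat.), CH2Cl2, 0 °C to rt
Reagents that add atoms: none
Why: In this Steglich esterification the carbodiimide activates the unhindered aliphatic acid and DMAP transfers the acyl group to the secondary alcohol with retention, while low temperature and catalytic DMAP are meant to suppress β-elimination of the aroyloxy group.

Step 19
Reactants: 26 (R)-1-[3,5-bis(benzyloxy)phenyl]propan-2-yl (R)-3-({2,4-bis(benzyloxy)-6-[(R)-2-(triisopropylsilyloxy)propyl]benzoyl}oxy)butanoate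
Product: 27 (R)-1-[3,5-bis(benzyloxy)phenyl]propan-2-yl (R)-3-({2,4-bis(benzyloxy)-6-[(R)-2-hydroxypropyl]benzoyl}oxy)butanoate
Conditions: HF·pyridine, pyridine, THF, 0 °C to rt
Reagents that add atoms: none
Why: Desilylation with pyridine-buffered HF·pyridine is mildly acidic, not basic, which should avoid both E1cB loss of the β-aroyloxy group and alkoxide attack of the freed hydroxyl on the neighbouring hindered aryl ester.

Step 20
Reactants: 27 (R)-1-[3,5-bis(benzyloxy)phenyl]propan-2-yl (R)-3-({2,4-bis(benzyloxy)-6-[(R)-2-hydroxypropyl]benzoyl}oxy)butanoate; 25 (R)-3-{[2,4-bis(benzyloxy)-6-methylbenzoyl]oxy}butanoic acid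
Product: 28 hexa-O-benzyl hansforester A (the target with all six phenols as benzyl ethers)
Conditions: 25 (1.5 equiv), DCC, DMAP (cat.), CH2Cl2, 0 °C to rt
Reagents that add atoms: none
Why: A second Steglich esterification acylates the side-chain hydroxyl of ring C with the aliphatic linker 1 acid with retention, which also removes the hydroxyl that could lactonise.

Step 21
Reactants: 28 hexa-O-benzyl hansforester A
Product: 29 hansforester A
Conditions: H2 (1 atm), Pd/C (10 wt % Pd), EtOAc/THF, rt
Reagents that add atoms: none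
Why: Hydrogenolysis of the six benzyl aryl ethers over palladium on carbon is neutral, and as none of the ester C–O bonds is benzylic the four esters and the four stereocentres should be unaffected.

Compound list
1 | methyl (R)-3-hydroxybutanoate | C[C@@H](O)CC(=O)OC | starting material
2 | methyl (R)-3-(triisopropylsilyloxy)butanoate | C[C@@H](O[Si](C(C)C)(C(C)C)C(C)C)CC(=O)OC | intermediate
3 | (R)-3-(triisopropylsilyloxy)butanal | C[C@@H](O[Si](C(C)C)(C(C)C)C(C)C)CC=O | intermediate
4 | 1-(triphenylphosphoranylidene)propan-2-one | CC(=O)C=P(c1ccccc1)(c1ccccc1)c1ccccc1 | starting material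
5 | (R,E)-6-(triisopropylsilyloxy)hept-3-en-2-one | CC(=O)/C=C/C[C@@H](C)O[Si](C(C)C)(C(C)C)C(C)C | intermediate
6 | dimethyl malonate | COC(=O)CC(=O)OC | starting material
7 | dimethyl 2-[(6R)-2-oxo-6-(triisopropylsilyloxy)heptan-4-yl]malonate (Michael adduct, both C4 epimers) | COC(=O)C(C(=O)OC)C(CC(C)=O)C[C@@H](C)O[Si](C(C)C)(C(C)C)C(C)C | intermediate
8 | methyl 2,4-dioxo-6-[(R)-2-(triisopropylsilyloxy)propyl]cyclohexane-1-carboxylate (C1/C6 diastereomers and enol tautomers) | COC(=O)C1C(=O)CC(=O)CC1C[C@@H](C)O[Si](C(C)C)(C(C)C)C(C)C | intermediate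
9 | methyl 2,4-dihydroxy-6-[(R)-2-(triisopropylsilyloxy)propyl]benzoate | COC(=O)c1c(O)cc(O)cc1C[C@@H](C)O[Si](C(C)C)(C(C)C)C(C)C | intermediate
10 | methyl 2,4-bis(benzyloxy)-6-[(R)-2-(triisopropylsilyloxy)propyl]benzoate | COC(=O)c1c(OCc2ccccc2)cc(OCc2ccccc2)cc1C[C@@H](C)O[Si](C(C)C)(C(C)C)C(C)C | intermediate
11 | 2,4-bis(benzyloxy)-6-[(R)-2-(triisopropylsilyloxy)propyl]benzoic acid | OC(=O)c1c(OCc2ccccc2)cc(OCc2ccccc2)cc1C[C@@H](C)O[Si](C(C)C)(C(C)C)C(C)C | intermediate
12 | sodium (R)-3-hydroxybutanoate | C[C@@H](O)CC(=O)[O-].[Na+] | starting material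
13 | allyl (R)-3-hydroxybutanoate | C[C@@H](O)CC(=O)OCC=C | intermediate
14 | 2,4-bis(benzyloxy)-6-[(R)-2-(triisopropylsilyloxy)propyl]benzoyl chloride | ClC(=O)c1c(OCc2ccccc2)cc(OCc2ccccc2)cc1C[C@@H](C)O[Si](C(C)C)(C(C)C)C(C)C | intermediate
15 | allyl (R)-3-({2,4-bis(benzyloxy)-6-[(R)-2-(triisopropylsilyloxy)propyl]benzoyl}oxy)butanoate | C=CCOC(=O)C[C@@H](C)OC(=O)c1c(OCc2ccccc2)cc(OCc2ccccc2)cc1C[C@@H](C)O[Si](C(C)C)(C(C)C)C(C)C | intermediate
16 | (R)-3-({2,4-bis(benzyloxy)-6-[(R)-2-(triisopropylsilyloxy)propyl]benzoyl}oxy)butanoic acid | OC(=O)C[C@@H](C)OC(=O)c1c(OCc2ccccc2)cc(OCc2ccccc2)cc1C[C@@H](C)O[Si](C(C)C)(C(C)C)C(C)C | intermediate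
17 | 5-[(R)-2-(triisopropylsilyloxy)propyl]benzene-1,3-diol | Oc1cc(O)cc(C[C@@H](C)O[Si](C(C)C)(C(C)C)C(C)C)c1 | intermediate
18 | {[(R)-1-[3,5-bis(benzyloxy)phenyl]propan-2-yl]oxy}triisopropylsilane | CC(C)[Si](C(C)C)(C(C)C)O[C@H](C)Cc1cc(OCc2ccccc2)cc(OCc2ccccc2)c1 | intermediate
19 | (R)-1-[3,5-bis(benzyloxy)phenyl]propan-2-ol | C[C@@H](O)Cc1cc(OCc2ccccc2)cc(OCc2ccccc2)c1 | intermediate
20 | orsellinic acid (2,4-dihydroxy-6-methylbenzoic acid) | Cc1cc(O)cc(O)c1C(=O)O | starting material
21 | benzyl 2,4-bis(benzyloxy)-6-methylbenzoate | Cc1cc(OCc2ccccc2)cc(OCc2ccccc2)c1C(=O)OCc1ccccc1 | intermediate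
22 | 2,4-bis(benzyloxy)-6-methylbenzoic acid | Cc1cc(OCc2ccccc2)cc(OCc2ccccc2)c1C(=O)O | intermediate
23 | 2,4-bis(benzyloxy)-6-methylbenzoyl chloride | Cc1cc(OCc2ccccc2)cc(OCc2ccccc2)c1C(Cl)=O | intermediate
24 | allyl (R)-3-{[2,4-bis(benzyloxy)-6-methylbenzoyl]oxy}butanoate | Cc1cc(OCc2ccccc2)cc(OCc2ccccc2)c1C(=O)O[C@H](C)CC(=O)OCC=C | intermediate
25 | (R)-3-{[2,4-bis(benzyloxy)-6-methylbenzoyl]oxy}butanoic acid | Cc1cc(OCc2ccccc2)cc(OCc2ccccc2)c1C(=O)O[C@H](C)CC(=O)O | intermediate
26 | (R)-1-[3,5-bis(benzyloxy)phenyl]propan-2-yl (R)-3-({2,4-bis(benzyloxy)-6-[(R)-2-(triisopropylsilyloxy)propyl]benzoyl}oxy)butanoate | CC(C)[Si](C(C)C)(C(C)C)O[C@H](C)Cc1cc(OCc2ccccc2)cc(OCc2ccccc2)c1C(=O)O[C@H](C)CC(=O)O[C@H](C)Cc1cc(OCc2ccccc2)cc(OCc2ccccc2)c1 | intermediate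
27 | (R)-1-[3,5-bis(benzyloxy)phenyl]propan-2-yl (R)-3-({2,4-bis(benzyloxy)-6-[(R)-2-hydroxypropyl]benzoyl}oxy)butanoate | C[C@@H](O)Cc1cc(OCc2ccccc2)cc(OCc2ccccc2)c1C(=O)O[C@H](C)CC(=O)O[C@H](C)Cc1cc(OCc2ccccc2)cc(OCc2ccccc2)c1 | intermediate
28 | hexa-O-benzyl hansforester A | Cc1cc(OCc2ccccc2)cc(OCc2ccccc2)c1C(=O)O[C@H](C)CC(=O)O[C@H](C)Cc1cc(OCc2ccccc2)cc(OCc2ccccc2)c1C(=O)O[C@H](C)CC(=O)O[C@H](C)Cc1cc(OCc2ccccc2)cc(OCc2ccccc2)c1 | intermediate
29 | hansforester A | Cc1cc(O)cc(O)c1C(=O)O[C@H](C)CC(=O)O[C@H](C)Cc1cc(O)cc(O)c1C(=O)O[C@H](C)CC(=O)O[C@H](C)Cc1cc(O)cc(O)c1 | target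

Total step count: 21. Longest linear sequence: 13 steps (steps 1 to 7, 9, 10, 18, 19, 20, 21).

Steps most likely to fail

1. Step 9. During activation the neighbouring silyloxy oxygen may attack the acyl chloride, with loss of the silyl group and closure of a six-membered lactone. The doubly ortho-substituted acyl chloride may also acylate the secondary alcohol too slowly. The fallback forms the same ester by Mitsunobu reaction, in which the hindered acid is the nucleophile and is never turned into an acyl electrophile. It sets out from acid 11. Commercial sodium (S)-3-hydroxybutanoate is O-allylated with allyl bromide in DMF, as in step 8, to give allyl (S)-3-hydroxybutanoate F1. Acid 11 and F1 with PPh3 and diisopropyl azodicarboxylate in toluene at 0 °C should give, by SN2 displacement with inversion, the (R)-configured ester 15, where the route is rejoined.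

2. Step 19. Removal of the bulky silyl group is slow. The freed secondary hydroxyl may therefore sit beside the aryl ester long enough for transesterification to the six-membered lactone, with loss of the linker 2–ring D alcohol. Fluoride may also trigger β-elimination of the aroyloxy group. The fallback reverses the order of the two ester bonds at ring C, so that the side-chain oxygen is acylated while the C1 carboxyl is a tert-butyl ester too hindered to be attacked. It sets out from acid 11.
   - N,N-dimethylformamide di-tert-butyl acetal in toluene at 80 °C gives tert-butyl 2,4-bis(benzyloxy)-6-[(R)-2-(triisopropylsilyloxy)propyl]benzoate F2.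
   - Bu4NF in THF gives tert-butyl 2,4-bis(benzyloxy)-6-[(R)-2-hydroxypropyl]benzoate F3.
   - Steglich esterification of F3 with acid 25 (DCC, DMAP, CH2Cl2) gives the ring A–linker 1–ring C tert-butyl ester F4.
   - Me3SiOTf and 2,6-lutidine in CH2Cl2 at 0 °C, then aqueous work-up, cleave the tert-butyl ester to the ring A–linker 1–ring C benzoic acid F5.
   - 1-Chloro-N,N,2-trimethylprop-1-en-1-amine gives the ring A–linker 1–ring C benzoyl chloride F6, which acylates alcohol 13 (Et3N, DMAP) to the ring A–linker 1–ring C–linker 2 allyl ester F7.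
   - Pd(PPh3)4 and morpholine give the ring A–linker 1–ring C–linker 2 acid F8.
   - Steglich esterification of F8 with alcohol 19 gives 28, where the route is rejoined.

3. Step 4. Methoxide may deprotonate the enone at the γ-position and expel the δ-silyloxy group to give a dienone. The Michael addition may also revert faster than the ring closes. The fallback is the complementary acetoacetate–enoate Michael–Claisen annulation, which forms ring bonds C1–C6 and C3–C4 instead and uses an acceptor whose γ-hydrogens are less acidic. It sets out from aldehyde 3. Wittig olefination with methyl (triphenylphosphoranylidene)acetate in CH2Cl2 gives methyl (R,E)-5-(triisopropylsilyloxy)hex-2-enoate F9. Methyl acetoacetate and NaOMe in MeOH at reflux add to F9 and give the Michael adduct dimethyl 2-acetyl-3-[(R)-2-(triisopropylsilyloxy)propyl]pentanedioate F10. Its acetyl enolate closes onto the distal ester to give dione ester 8, where the route is rejoined.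

Further compounds
F1 | step 9 | allyl (S)-3-hydroxybutanoate | C[C@H](O)CC(=O)OCC=C
F2 | step 19 | tert-butyl 2,4-bis(benzyloxy)-6-[(R)-2-(triisopropylsilyloxy)propyl]benzoate | CC(C)(C)OC(=O)c1c(OCc2ccccc2)cc(OCc2ccccc2)cc1C[C@@H](C)O[Si](C(C)C)(C(C)C)C(C)C
F3 | step 19 | tert-butyl 2,4-bis(benzyloxy)-6-[(R)-2-hydroxypropyl]benzoate | CC(C)(C)OC(=O)c1c(OCc2ccccc2)cc(OCc2ccccc2)cc1C[C@@H](C)O
F4 | step 19 | tert-butyl 2,4-bis(benzyloxy)-6-{(R)-2-[((R)-3-{[2,4-bis(benzyloxy)-6-methylbenzoyl]oxy}butanoyl)oxy]propyl}benzoate | Cc1cc(OCc2ccccc2)cc(OCc2ccccc2)c1C(=O)O[C@H](C)CC(=O)O[C@H](C)Cc1cc(OCc2ccccc2)cc(OCc2ccccc2)c1C(=O)OC(C)(C)C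
F5 | step 19 | 2,4-bis(benzyloxy)-6-{(R)-2-[((R)-3-{[2,4-bis(benzyloxy)-6-methylbenzoyl]oxy}butanoyl)oxy]propyl}benzoic acid | Cc1cc(OCc2ccccc2)cc(OCc2ccccc2)c1C(=O)O[C@H](C)CC(=O)O[C@H](C)Cc1cc(OCc2ccccc2)cc(OCc2ccccc2)c1C(=O)O
F6 | step 19 | 2,4-bis(benzyloxy)-6-{(R)-2-[((R)-3-{[2,4-bis(benzyloxy)-6-methylbenzoyl]oxy}butanoyl)oxy]propyl}benzoyl chloride | Cc1cc(OCc2ccccc2)cc(OCc2ccccc2)c1C(=O)O[C@H](C)CC(=O)O[C@H](C)Cc1cc(OCc2ccccc2)cc(OCc2ccccc2)c1C(Cl)=O
F7 | step 19 | allyl (R)-3-[(2,4-bis(benzyloxy)-6-{(R)-2-[((R)-3-{[2,4-bis(benzyloxy)-6-methylbenzoyl]oxy}butanoyl)oxy]propyl}benzoyl)oxy]butanoate | Cc1cc(OCc2ccccc2)cc(OCc2ccccc2)c1C(=O)O[C@H](C)CC(=O)O[C@H](C)Cc1cc(OCc2ccccc2)cc(OCc2ccccc2)c1C(=O)O[C@H](C)CC(=O)OCC=C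
F8 | step 19 | (R)-3-[(2,4-bis(benzyloxy)-6-{(R)-2-[((R)-3-{[2,4-bis(benzyloxy)-6-methylbenzoyl]oxy}butanoyl)oxy]propyl}benzoyl)oxy]butanoic acid | Cc1cc(OCc2ccccc2)cc(OCc2ccccc2)c1C(=O)O[C@H](C)CC(=O)O[C@H](C)Cc1cc(OCc2ccccc2)cc(OCc2ccccc2)c1C(=O)O[C@H](C)CC(=O)O
F9 | step 4 | methyl (R,E)-5-(triisopropylsilyloxy)hex-2-enoate | COC(=O)/C=C/C[C@@H](C)O[Si](C(C)C)(C(C)C)C(C)C
F10 | step 4 | dimethyl 2-acetyl-3-[(R)-2-(triisopropylsilyloxy)propyl]pentanedioate | COC(=O)CC(C[C@@H](C)O[Si](C(C)C)(C(C)C)C(C)C)C(C(C)=O)C(=O)OC
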